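The numbers of this flask stand for no real mixture; the rest is arithmetic.

In the first seconds each coupling of electrophile with nucleophile sets acid free, and the question is who holds that acid, since winter and summer differ in their free base.

- winter: electrophile 0.20 mM; nucleophile 0.500 mM; free base 0.160 mM; protic impurity 0.0200 mM; time 20 s
- summer: electrophile 0.20 mM; nucleophile 0.500 mM; free base 0.320 mM; protic impurity 0.0200 mM; time 20 s

    electrophile + nucleophile → acid set free + target (k1 = 150 L mol⁻¹ s⁻¹)
    nucleophile + acid set free ⇌ protonated nucleophile, settled at all times (K2 = 4.0 × 10⁵ L mol⁻¹)
    acid set free + free base ⇌ salt of the base (K3 = 1.1 × 10⁶ L mol⁻¹, k3 = 1300 L mol⁻¹ s⁻¹)
    protic impurity + free base → quenched reagent (k4 = 1600 L mol⁻¹ s⁻¹)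
    2 free base → self-condensation product (k5 = 120 L mol⁻¹ s⁻¹)
    electrophile + target → side product (k6 = 460 L mol⁻¹ s⁻¹)

- part of the electrophile that has reacted at the end, winter
- part of the electrophile that has reacted at the end, summer
- what raising the concentration of free base from its lowest to its highest value here does to the part of the electrophile that has reacted (changes below 5 percentage points count as none) (it falls / it rises / no change)

- in percentages every species weighs as the electrophile in it: one side product counts as two
- two of one species on the left: rate k times its square, two consumed each time
- run time (winter): 20 s

I climb the ladder of times from the fastest rung. The balance between acid and nucleophile comes first, being kept at all times, so in winter free acid starts at about one part in 200 of the protonated nucleophile. Next, in winter, comes the protic impurity, with a half-life of 2.7 s against free base. Then comes capture of acid by free base in winter, 3.3 s for the forward step alone, but that clock acts on free acid, the small part. Slower still are the target's loss to the electrophile, 7.5 s, and the electrophile's coupling, 9.2 s, both with partners as charged; since the target's time is shorter than the electrophile's, I expect side product to compete with target in winter.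

I treat the base's capture as a small correction to the nucleophile's hold. With K = 4.0 × 10⁵ L mol⁻¹ for the nucleophile's balance, k = 1300 L mol⁻¹ s⁻¹ for capture, and N and B the charges of nucleophile and free base, I estimate that acid leaks from protonated nucleophile to free base in a pseudo-first-order way, forward step alone, with time τ = K·N/(k·B). That is 962 s in winter and 481 s in summer. Dividing by 2, as if the protonated nucleophile grew evenly from nothing, I get the leak share t/(2τ), my estimate of the salt of the base per protonated nucleophile at time t: 1.04% in winter and 2.08% in summer. Free base meets the electrophile in no step of the scheme, and because τ is far longer than the run even in summer, I commit to no change in the trend; my reckoning gives no percentage.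

The forecast says 78% for winter, 78.5% for summer and no change, on the ground that “The nucleophile mops up the released acid far faster than the base can”.

The simulation gives 78.6% in winter and 78.6% in summer, so the trend is no change, the two differing by 0.027 percentage points. At 20 s the salt of the base stands at 1.34% of the protonated nucleophile in winter, against a leak share of 1.04%, and at 2.18% in summer, against 2.08%. The neighbouring flask is the summer flask read at 30 s, where the same reckoning gives a leak share of 3.12%. Its reading is 3.21%, and in that flask 89.7% of the electrophile has reacted.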